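**Strategy.** In the oxolane ring (O1, C2 aryl, C3 CH2OH, C4 OH/benzyl, C5), C3 at the ester oxidation level is flanked by the ring oxygen on C2 (β-alkoxy) and by the tertiary carbinol C4 (β-hydroxy): an oxa-Michael/aldol retron. The route therefore rests on cutting C3–C4. An enantioselective [3+2] annulation of a 1-hydroxy-3-arylpropan-2-one and a methyl 3-arylpropiolate forms O1–C2, then closes the ring by C3–C4 aldol attack, giving a 4-hydroxy-4,5-dihydrofuran-3-carboxylate; its C4 hydroxyl directs cis-hydrogenation to the all-cis oxolane. One bromo-oxolane serves both halves: acid rearranges part of it to the aryltetralin, and borylation/Suzuki coupling joins the two.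

Key step: step 4

Remark on stereochemistry: the oxolane half as drawn is (2R,3R,4S), with aryl, hydroxymethyl and benzyl on one face and the C4 hydroxyl on the other; the tetralin half is (2S,3S,4S) in naphthalen-2-ol numbering, and both halves have the same configuration at the two carbons they share biogenetically, so one intermediate can serve both.

Assumption: compounds 1 and 6 are taken as commercial. The step 4 catalyst is the bifunctional iminophosphorane–thiourea (BIMP type) made by Staudinger reaction of tris(4-methoxyphenyl)phosphine with tert-leucine-derived 1-[3,5-bis(trifluoromethyl)phenyl]-3-(1-azido-3,3-dimethylbutan-2-yl)thiourea. Which antipode gives (4S) cannot be predicted; both are accessible from D- or L-tert-leucine and the appropriate one is used.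

**Step 1**
Reactants: 1 4-(benzyloxy)-3-bromo-5-methoxybenzaldehyde; 2 dimethyl (1-diazo-2-oxopropyl)phosphonate
Product: 3 2-(benzyloxy)-1-bromo-5-ethynyl-3-methoxybenzene
Conditions: 2 (1.2 equiv), K2CO3 (2 equiv), MeOH, 0 °C to rt
Reagents that add atoms: 2 dimethyl (1-diazo-2-oxopropyl)phosphonate, CC(=O)C(=[N+]=[N-])P(=O)(OC)OC
Why: Seyferth–Gilbert homologation in its Ohira–Bestmann variant should convert the non-enolisable aryl aldehyde into the terminal alkyne under carbonate/methanol conditions that leave the aryl bromide and the benzyl ether untouched.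

**Step 2**
Reactants: 3 2-(benzyloxy)-1-bromo-5-ethynyl-3-methoxybenzene; 4 methyl chloroformate
Product: 5 methyl 3-[4-(benzyloxy)-3-bromo-5-methoxyphenyl]prop-2-ynoate
Conditions: LiN(SiMe3)2 (1.1 equiv), THF, −78 °C; then 4, −78 to 0 °C
Reagents that add atoms: 4 methyl chloroformate, COC(=O)Cl
Why: Deprotonation of the terminal alkyne by the amide base (no halogen–lithium exchange at the aryl bromide) and C-acylation of the lithium acetylide with the chloroformate should give the ynoate.

**Step 3**
Reactants: 6 [4-(benzyloxy)-3-methoxyphenyl]acetic acid; 7 tris(trimethylsilyloxy)ethene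
Product: 10 1-[4-(benzyloxy)-3-methoxyphenyl]-3-hydroxypropan-2-one, via arylacetyl chloride 8 (not isolated), via silylated hydroxy keto ester 9 (not isolated)
Conditions: (COCl)2, DMF (cat.), CH2Cl2, 0 °C to rt, concentrate; 7, neat, 90 °C; then 1 M aq. HCl, dioxane, 80 °C
Reagents that add atoms: 7 tris(trimethylsilyloxy)ethene, C[Si](C)(C)OC=C(O[Si](C)(C)C)O[Si](C)(C)C
Why: C-acylation of the ketene silyl acetal by the acid chloride, then hydrolysis and decarboxylation of the α-hydroxy-β-keto acid (hydroxymethyl ketone synthesis from acid chlorides), should give the 1-hydroxy-2-ketone without base, so the enolisable benzyl ketone does not isomerise.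

**Step 4**
Reactants: 5 methyl 3-[4-(benzyloxy)-3-bromo-5-methoxyphenyl]prop-2-ynoate; 10 1-[4-(benzyloxy)-3-methoxyphenyl]-3-hydroxypropan-2-one
Product: 12 methyl (4S)-2-[4-(benzyloxy)-3-bromo-5-methoxyphenyl]-4-{[4-(benzyloxy)-3-methoxyphenyl]methyl}-4-hydroxy-4,5-dihydrofuran-3-carboxylate, via allenolate oxa-Michael adduct 11 (not isolated)
Conditions: 10 (1.2 equiv), chiral iminophosphorane–thiourea Brønsted base (10 mol%), 4 Å MS, toluene, −20 °C
Reagents that add atoms: none
Why: Proposed new method: the chiral iminophosphorane deprotonates the primary hydroxyl of 10, the alkoxide adds to the β-carbon of ynoate 5 (oxa-Michael, O1–C2) to give allenolate 11, and its in-plane vinyl carbanion C3 attacks the tethered ketone carbon C4 in a 5-exo-trig aldol closure that forms the C3–C4 bond and the dihydrofuran ring, with proton transfer from the next molecule of 10 turning the catalyst over. The closest known reaction types are the achiral base-mediated oxa-Michael/aldol annulation of α-hydroxy ketones with alkynoates (the oxygen-first route to interrupted Feist–Benary products), the cinchona-catalysed enantioselective interrupted Feist–Benary reaction and iminophosphorane–thiourea-catalysed enantioselective oxa-Michael additions; their combination on a 3-arylpropiolate is unprecedented. The only new stereocentre, C4, should be set by the catalyst, whose thiourea and iminophosphoranium N–H groups hold the ester enolate and the ketone oxygen so that one ketone face is presented to C3. The step needs O- over C-nucleophilicity of the enolisable benzyl ketone, β-regioselectivity, and ring closure faster than protonation of 11. Hydrogen-bond-directed activation of the hydroxyl, the polarisation of the ynoate, and the intramolecularity of the aldol in an aprotic medium should secure these, while the low temperature should suppress retro-aldol erosion and dehydration to the furan.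

**Step 5**
Reactants: 12 methyl (4S)-2-[4-(benzyloxy)-3-bromo-5-methoxyphenyl]-4-{[4-(benzyloxy)-3-methoxyphenyl]methyl}-4-hydroxy-4,5-dihydrofuran-3-carboxylate
Product: 13 methyl (2R,3R,4S)-2-[4-(benzyloxy)-3-bromo-5-methoxyphenyl]-4-{[4-(benzyloxy)-3-methoxyphenyl]methyl}-4-hydroxyoxolane-3-carboxylate
Conditions: H2 (50 bar), [Ir(cod)(PCy3)(py)]PF6 (10 mol%), CH2Cl2, rt
Reagents that add atoms: none
Why: Hydroxyl-directed homogeneous hydrogenation should deliver both hydrogens to C2 and C3 from the face of the iridium-bound C4 hydroxyl (syn addition), which places aryl and ester cis to each other and to the benzyl group and so fixes C2 (R) and C3 (R) from C4, while the aryl bromide and benzyl ethers are inert to this catalyst.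

**Step 6**
Reactants: 13 methyl (2R,3R,4S)-2-[4-(benzyloxy)-3-bromo-5-methoxyphenyl]-4-{[4-(benzyloxy)-3-methoxyphenyl]methyl}-4-hydroxyoxolane-3-carboxylate
Product: 14 (3S,4R,5R)-5-[4-(benzyloxy)-3-bromo-5-methoxyphenyl]-3-{[4-(benzyloxy)-3-methoxyphenyl]methyl}-4-(hydroxymethyl)oxolan-3-ol
Conditions: i-Bu2AlH (5 equiv), CH2Cl2, −78 to −20 °C; aq. potassium sodium tartrate
Reagents that add atoms: none
Why: Low-temperature ester reduction with the Lewis-acidic, weakly basic aluminium hydride should give the primary alcohol without epimerisation at C3 or retro-oxa-Michael ring opening, and leaves the C–Br bond intact.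

**Step 7**
Reactants: 14 (3S,4R,5R)-5-[4-(benzyloxy)-3-bromo-5-methoxyphenyl]-3-{[4-(benzyloxy)-3-methoxyphenyl]methyl}-4-(hydroxymethyl)oxolan-3-ol (one portion)
Product: 15 (2S,3S,4S)-6-(benzyloxy)-4-[4-(benzyloxy)-3-bromo-5-methoxyphenyl]-2,3-bis(hydroxymethyl)-7-methoxy-1,2,3,4-tetrahydronaphthalen-2-ol
Conditions: CF3CO2H/CH2Cl2 (1:4), 0 °C to rt; aq. NaHCO3/MeOH work-up
Reagents that add atoms: none
Why: Acid-induced ionisation of the benzylic C2–O1 bond should give a para-alkoxybenzyl cation that is trapped by the benzyl arene at its position para to methoxy (intramolecular Friedel–Crafts alkylation, the olivil-to-cycloolivil isomerisation), leaving the two carbinol-bearing centres untouched and forming the new aryl-bearing centre trans to the neighbouring hydroxymethyl group (aryl pseudo-equatorial).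

**Step 8**
Reactants: 14 (3S,4R,5R)-5-[4-(benzyloxy)-3-bromo-5-methoxyphenyl]-3-{[4-(benzyloxy)-3-methoxyphenyl]methyl}-4-(hydroxymethyl)oxolan-3-ol (second portion); 16 bis(pinacolato)diboron; 15 (2S,3S,4S)-6-(benzyloxy)-4-[4-(benzyloxy)-3-bromo-5-methoxyphenyl]-2,3-bis(hydroxymethyl)-7-methoxy-1,2,3,4-tetrahydronaphthalen-2-ol
Product: 18 tetra-O-benzyl ether of the target, via pinacol boronate 17 (not isolated)
Conditions: 14 (1.2 equiv), 16 (1.4 equiv), Pd(OAc)2 (5 mol%), SPhos (10 mol%), KOAc, 1,4-dioxane, 90 °C; then 15 (1.0 equiv), aq. K3PO4, 90 °C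
Reagents that add atoms: none
Why: One-pot Miyaura borylation of 14 and Suzuki–Miyaura cross-coupling of boronate 17 with bromide 15 should form the 2,2'-dioxygenated biaryl bond, the bulky electron-rich biarylphosphine tolerating the ortho-benzyloxy groups and free hydroxyls, with no stereocentre involved.

**Step 9**
Reactants: 18 tetra-O-benzyl ether of the target
Product: 19 CNP0344108.1
Conditions: H2 (1 atm), 10% Pd/C (palladium metal on carbon), EtOAc/MeOH, rt, stopped at full debenzylation
Reagents that add atoms: none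
Why: Hydrogenolysis of the four aryl benzyl ethers is much faster than cleavage of the dialkyl benzylic C–O bond of the oxolane, so mild, monitored global debenzylation should give the target with all six stereocentres intact.

**Compound list**
1 | 4-(benzyloxy)-3-bromo-5-methoxybenzaldehyde | O=Cc1cc(OC)c(OCc2ccccc2)c(Br)c1 | starting material
2 | dimethyl (1-diazo-2-oxopropyl)phosphonate | CC(=O)C(=[N+]=[N-])P(=O)(OC)OC | starting material
3 | 2-(benzyloxy)-1-bromo-5-ethynyl-3-methoxybenzene | C#Cc1cc(OC)c(OCc2ccccc2)c(Br)c1 | intermediate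
4 | methyl chloroformate | COC(=O)Cl | starting material
5 | methyl 3-[4-(benzyloxy)-3-bromo-5-methoxyphenyl]prop-2-ynoate | COC(=O)C#Cc1cc(OC)c(OCc2ccccc2)c(Br)c1 | intermediate
6 | [4-(benzyloxy)-3-methoxyphenyl]acetic acid | OC(=O)Cc1ccc(OCc2ccccc2)c(OC)c1 | starting material
7 | tris(trimethylsilyloxy)ethene | C[Si](C)(C)OC=C(O[Si](C)(C)C)O[Si](C)(C)C | starting material
8 | [4-(benzyloxy)-3-methoxyphenyl]acetyl chloride | O=C(Cl)Cc1ccc(OCc2ccccc2)c(OC)c1 | intermediate (not isolated)
9 | trimethylsilyl 4-[4-(benzyloxy)-3-methoxyphenyl]-3-oxo-2-(trimethylsilyloxy)butanoate | C[Si](C)(C)OC(C(=O)Cc1ccc(OCc2ccccc2)c(OC)c1)C(=O)O[Si](C)(C)C | intermediate (not isolated)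
10 | 1-[4-(benzyloxy)-3-methoxyphenyl]-3-hydroxypropan-2-one | OCC(=O)Cc1ccc(OCc2ccccc2)c(OC)c1 | intermediate
11 | allenolate (vinyl anion) from O-addition of 10 to the β-carbon of 5 | COC(=O)[C-]=C(OCC(=O)Cc1ccc(OCc2ccccc2)c(OC)c1)c1cc(OC)c(OCc2ccccc2)c(Br)c1 | intermediate (not isolated)
12 | methyl (4S)-2-[4-(benzyloxy)-3-bromo-5-methoxyphenyl]-4-{[4-(benzyloxy)-3-methoxyphenyl]methyl}-4-hydroxy-4,5-dihydrofuran-3-carboxylate | COc1cc(C[C@@]2(O)COC(c3cc(OC)c(OCc4ccccc4)c(Br)c3)=C2C(=O)OC)ccc1OCc1ccccc1 | intermediate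
13 | methyl (2R,3R,4S)-2-[4-(benzyloxy)-3-bromo-5-methoxyphenyl]-4-{[4-(benzyloxy)-3-methoxyphenyl]methyl}-4-hydroxyoxolane-3-carboxylate (aryl, ester and benzyl on one face) | COc1cc(C[C@@]2(O)CO[C@@H](c3cc(OC)c(OCc4ccccc4)c(Br)c3)[C@H]2C(=O)OC)ccc1OCc1ccccc1 | intermediate
14 | (3S,4R,5R)-5-[4-(benzyloxy)-3-bromo-5-methoxyphenyl]-3-{[4-(benzyloxy)-3-methoxyphenyl]methyl}-4-(hydroxymethyl)oxolan-3-ol | COc1cc(C[C@@]2(O)CO[C@@H](c3cc(OC)c(OCc4ccccc4)c(Br)c3)[C@H]2CO)ccc1OCc1ccccc1 | intermediate
15 | (2S,3S,4S)-6-(benzyloxy)-4-[4-(benzyloxy)-3-bromo-5-methoxyphenyl]-2,3-bis(hydroxymethyl)-7-methoxy-1,2,3,4-tetrahydronaphthalen-2-ol | COc1cc([C@H]2c3cc(OCc4ccccc4)c(OC)cc3C[C@@](O)(CO)[C@@H]2CO)cc(Br)c1OCc1ccccc1 | intermediate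
16 | bis(pinacolato)diboron | CC1(C)OB(OC1(C)C)B1OC(C)(C)C(C)(C)O1 | starting material
17 | pinacol boronate of 14 (Bpin in place of Br) | COc1cc(C[C@@]2(O)CO[C@@H](c3cc(OC)c(OCc4ccccc4)c(B4OC(C)(C)C(C)(C)O4)c3)[C@H]2CO)ccc1OCc1ccccc1 | intermediate (not isolated)
18 | tetra-O-benzyl ether of the target (all four phenols benzylated) | COc1cc(C[C@@]2(O)CO[C@@H](c3cc(OC)c(OCc4ccccc4)c(-c4cc([C@H]5c6cc(OCc7ccccc7)c(OC)cc6C[C@@](O)(CO)[C@@H]5CO)cc(OC)c4OCc4ccccc4)c3)[C@H]2CO)ccc1OCc1ccccc1 | intermediate
19 | CNP0344108.1 (5,5'-linked all-cis oxolane lignan / aryltetralin lignan dimer) | COc1cc(C[C@@]2(O)CO[C@@H](c3cc(OC)c(O)c(-c4cc([C@H]5c6cc(O)c(OC)cc6C[C@@](O)(CO)[C@@H]5CO)cc(OC)c4O)c3)[C@H]2CO)ccc1O | target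

**Step count and risks**
Total steps: 9. Longest linear sequence: 8 (steps 1, 2, 4, 5, 6, 7, 8, 9).

Step 4 (bears the label). What may go wrong: poor enantiofacial discrimination in the ring-closing aldol or its erosion by retro-aldol, protonation of the allenolate before ring closure, or C- instead of O-addition of the hydroxy ketone. The fallback replaces catalyst control by a traceless ester auxiliary and diastereomer separation, using known chemistry. It sets out from 3, whose lithium acetylide is acylated with (1R,2S,5R)-menthyl chloroformate to give the menthyl ynoate F1. The achiral base-mediated oxa-Michael/aldol annulation of F1 with 10 (Cs2CO3 cat., toluene) should give the two C4-epimeric menthyl dihydrofuran esters, the (4S) ester F2 and the (4R) ester F3. These are diastereomers and are separated by chromatography or crystallisation. F2 is hydrogenated as in step 5 to the menthyl oxolane ester F4, and reduction with i-Bu2AlH releases menthol and comes back to the route at 14.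

Step 5. What may go wrong: no turnover at the tetrasubstituted donor–acceptor C2=C3 bond, or dehydration of the tertiary alcohol to the furan promoted by acidic cationic iridium hydrides. The fallback masks the C–Br bond so that a neutral heterogeneous, substrate-controlled hydrogenation can be used. It sets out from 12: Miyaura borylation (16, Pd(OAc)2, SPhos, KOAc) gives the dihydrofuran boronate F5. H2 over 5% Rh/Al2O3 in EtOAc should add from the less hindered, hydroxyl-bearing face to give the all-cis oxolane ester boronate F6. i-Bu2AlH reduction then gives 17, here isolated, where the route is rejoined. Part of 17 is converted with CuBr2 in MeOH/H2O (bromodeboronation) into 14 for step 7.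

Step 7. What may go wrong: sluggish ionisation of the C2–O1 bond, because the para-benzyloxy group is twisted out of conjugation by its two ortho neighbours and the bromine withdraws electron density, with loss of benzyl groups under more forcing acid. The fallback uses free-phenol-assisted cyclisation. It sets out from 14: BCl3/pentamethylbenzene in CH2Cl2 at −78 °C, then MeOH, cleaves both aryl benzyl ethers, and the freed para-phenol should drive the cyclisation to the bromo-cycloolivil F7. Suzuki coupling of F7 with 17 as in step 8 gives the di-O-benzyl biaryl F8, and hydrogenolysis as in step 9 comes back to the route at 19.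

**Further compounds**
F1 | step 4 | (1R,2S,5R)-menthyl 3-[4-(benzyloxy)-3-bromo-5-methoxyphenyl]prop-2-ynoate | CC(C)[C@@H]1CC[C@@H](C)C[C@H]1OC(=O)C#Cc1cc(OC)c(OCc2ccccc2)c(Br)c1
F2 | step 4 | (1R,2S,5R)-menthyl (4S)-2-[4-(benzyloxy)-3-bromo-5-methoxyphenyl]-4-{[4-(benzyloxy)-3-methoxyphenyl]methyl}-4-hydroxy-4,5-dihydrofuran-3-carboxylate | COc1cc(C[C@@]2(O)COC(c3cc(OC)c(OCc4ccccc4)c(Br)c3)=C2C(=O)O[C@@H]5C[C@H](C)CC[C@H]5C(C)C)ccc1OCc1ccccc1
F3 | step 4 | (1R,2S,5R)-menthyl (4R)-2-[4-(benzyloxy)-3-bromo-5-methoxyphenyl]-4-{[4-(benzyloxy)-3-methoxyphenyl]methyl}-4-hydroxy-4,5-dihydrofuran-3-carboxylate | COc1cc(C[C@]2(O)COC(c3cc(OC)c(OCc4ccccc4)c(Br)c3)=C2C(=O)O[C@@H]5C[C@H](C)CC[C@H]5C(C)C)ccc1OCc1ccccc1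
F4 | step 4 | (1R,2S,5R)-menthyl (2R,3R,4S)-2-[4-(benzyloxy)-3-bromo-5-methoxyphenyl]-4-{[4-(benzyloxy)-3-methoxyphenyl]methyl}-4-hydroxyoxolane-3-carboxylate | COc1cc(C[C@@]2(O)CO[C@@H](c3cc(OC)c(OCc4ccccc4)c(Br)c3)[C@H]2C(=O)O[C@@H]5C[C@H](C)CC[C@H]5C(C)C)ccc1OCc1ccccc1
F5 | step 5 | methyl (4S)-2-[4-(benzyloxy)-3-methoxy-5-(4,4,5,5-tetramethyl-1,3,2-dioxaborolan-2-yl)phenyl]-4-{[4-(benzyloxy)-3-methoxyphenyl]methyl}-4-hydroxy-4,5-dihydrofuran-3-carboxylate | COc1cc(C[C@@]2(O)COC(c3cc(OC)c(OCc4ccccc4)c(B4OC(C)(C)C(C)(C)O4)c3)=C2C(=O)OC)ccc1OCc1ccccc1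
F6 | step 5 | methyl (2R,3R,4S)-2-[4-(benzyloxy)-3-methoxy-5-(4,4,5,5-tetramethyl-1,3,2-dioxaborolan-2-yl)phenyl]-4-{[4-(benzyloxy)-3-methoxyphenyl]methyl}-4-hydroxyoxolane-3-carboxylate | COc1cc(C[C@@]2(O)CO[C@@H](c3cc(OC)c(OCc4ccccc4)c(B4OC(C)(C)C(C)(C)O4)c3)[C@H]2C(=O)OC)ccc1OCc1ccccc1
F7 | step 7 | (2S,3S,4S)-4-(3-bromo-4-hydroxy-5-methoxyphenyl)-2,3-bis(hydroxymethyl)-7-methoxy-1,2,3,4-tetrahydronaphthalene-2,6-diol | COc1cc([C@H]2c3cc(O)c(OC)cc3C[C@@](O)(CO)[C@@H]2CO)cc(Br)c1O
F8 | step 7 | di-O-benzyl ether of the target (benzyl groups on the two phenols of the oxolane half only) | COc1cc(C[C@@]2(O)CO[C@@H](c3cc(OC)c(OCc4ccccc4)c(-c4cc([C@H]5c6cc(O)c(OC)cc6C[C@@](O)(CO)[C@@H]5CO)cc(OC)c4O)c3)[C@H]2CO)ccc1OCc1ccccc1
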